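**Assumption:** the target has no stereocentre (planar, achiral), so the "single enantiomer" is the compound itself. 4,6-Dibromo-1H-indole (CAS 99910-50-6) is taken as a catalogue compound.

**Retrosynthetic overview**
1. Target 3 is 2,3,4,6-tetrabromo-1H-indole, that is, a 4,6-dibromoindole core carrying two further C–Br bonds on the pyrrole ring.
2. Disconnect C2–Br and C3–Br (electrophilic bromination) to reach commercial 4,6-dibromo-1H-indole 1.
3. Forward order: C3 is brominated first (gives 2), then C2, in the same flask.
4. No ring is formed, because both rings of the indole are bought in 1.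

**Route**

Step 1
Reactants: 1 4,6-dibromo-1H-indole
Product: 3 2,3,4,6-tetrabromo-1H-indole, via 3,4,6-tribromo-1H-indole 2 (not isolated)
Conditions: NBS (2 × 1.0 equiv, recrystallised, second portion after 1 is consumed), dry SiO2, dry CH2Cl2, 0 °C → rt, dark, N2; filter, aq. Na2S2O3/NaHCO3 wash, flash chromatography
Reagents that add atoms: N-bromosuccinimide (NBS), O=C1CCC(=O)N1Br
Why: Electrophilic aromatic substitution (SEAr bromination with NBS) goes first to the most nucleophilic indole carbon C3 to give 2, the second equivalent takes the only free pyrrole position C2, the benzo ring deactivated by two bromines is left alone at exactly two equivalents, and no stereocentre is created.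

**Compound list**
1 | 4,6-dibromo-1H-indole | Brc1cc(Br)c2cc[nH]c2c1 | starting material
2 | 3,4,6-tribromo-1H-indole | Brc1cc(Br)c2c(Br)c[nH]c2c1 | intermediate
3 | 2,3,4,6-tetrabromo-1H-indole | Brc1cc(Br)c2c(Br)c(Br)[nH]c2c1 | target

**Total step count:** 1
**Longest linear sequence:** 1

**Steps most likely to fail**
The route has one step, so the ranking has one entry.

Step 1 has three risks:
- The reaction may stall at the acid- and light-sensitive 3-bromoindole 2, which also carries peri strain between the C3 and C4 bromines, or 2 may decompose.
- Any excess NBS may over-brominate at C7 or C5.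
- Traces of water may divert the 3-bromoindole to oxindole or isatin products.

Fallback, setting out from 1 and coming back at 3: the C2–Br bond is made by deoxybromination of a lactam instead of by SEAr.
- Compound 1 is treated with pyridinium tribromide (3 equiv) in aqueous t-BuOH at rt to give 3,3,4,6-tetrabromoindolin-2-one F1.
- Zn dust in AcOH at rt removes the geminal bromines without touching the aryl bromides and gives 4,6-dibromoindolin-2-one F2.
- POBr3 and imidazole in 1,2-dichloroethane at reflux convert the lactam into 2,4,6-tribromo-1H-indole F3.
- One equivalent of NBS in DMF at 0 °C then brominates C3, the only free pyrrole carbon, and gives 3.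

Further compounds
F1 | step 1 | 3,3,4,6-tetrabromoindolin-2-one | O=C1Nc2cc(Br)cc(Br)c2C1(Br)Br
F2 | step 1 | 4,6-dibromoindolin-2-one | O=C1Cc2c(Br)cc(Br)cc2N1
F3 | step 1 | 2,4,6-tribromo-1H-indole | Brc1cc(Br)c2cc(Br)[nH]c2c1
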